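**Plan**

- Retrosynthetic cuts, in order: the tiglate acyl–O bond; the phenol and alcohol masks together with the quinone oxidation level; the C3–C4 bond of the side-chain ring (6π electrocyclization of an o-quinoid vinylketene); the C1–C(vinyl) bond (vinyllithium plus benzocyclobutenedione); the two bonds of the four-membered ring (aryne plus ketene acetal).
- Forward order: the benzene ring is bought and the cyclobutene ring is fused on and oxidized to the 1,2-dione. The chiral C8 chain is then joined as a 1-substituted vinyllithium. The second six-membered ring arises by strain-driven ring expansion, and oxidation, deprotection and esterification follow.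
- Enabling feature: the side-chain ring is a six-membered carbocycle oxygenated at C1 and C4 and fused through C4a/C8a to a benzene ring, with the chain on C2 and only hydrogen on C3. C1 can therefore be a cyclobutenol carbon, C4 the cyclobutenone carbonyl (later ketene) carbon, C4a–C8a the benzo fusion and C2=C3 a CH2=C(R) group, so opening the four-membered ring drives the C3–C4 closure.
- The new ring emerges as a hydroquinone. Masked as its diacetate, it lets (NH4)2Ce(NO3)6 remove both methyl ethers oxidatively from the other ring; cyclobutenone, silyl ether, acetates and methyl ethers are all gone at the end.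
- Stereochemistry: the single (S) centre comes from a Brown allylation of 2-bromoacrolein (reagent control) and no bond to it is broken afterwards. The (E) ester geometry is bought with tiglic acid.

Key step: step 9

Remark: naphthazarins interconvert rapidly between their 1,4- and 5,8-quinone tautomers, so alkannin and the target are each a single compound; both are written in the tautomer of the target SMILES.

**Route**

Step 1
Reactants: 1 2-bromo-1,4-dimethoxybenzene; 2 1,1-diethoxyethene
Product: 5 2,5-dimethoxybicyclo[4.2.0]octa-1,3,5-trien-7-one (3,6-dimethoxybenzocyclobutenone), via dimethoxybenzyne 3 (not isolated), via diethyl ketal 4 (not isolated)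
Conditions: NaNH2 (2.5 equiv), 2 (3 equiv), THF, reflux; then 1 M HCl, THF, rt
Reagents that add atoms: water (SMILES: O)
Why: NaNH2 dehydrobrominates 1 to the symmetrical aryne 3, whose [2+2] cycloaddition with the electron-rich ketene acetal 2 (aryne–ketene acetal cycloaddition, no regiochemical issue by symmetry) gives ketal 4, which is hydrolysed on acidic work-up to the benzocyclobutenone.

Step 2
Reactants: 5 2,5-dimethoxybicyclo[4.2.0]octa-1,3,5-trien-7-one
Product: 6 8,8-dibromo-2,5-dimethoxybicyclo[4.2.0]octa-1,3,5-trien-7-one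
Conditions: NBS (2.2 equiv), AIBN (cat.), PhCF3, reflux
Reagents that add atoms: N-bromosuccinimide (SMILES: O=C1CCC(=O)N1Br)
Why: Wohl–Ziegler radical bromination should occur twice at the methylene that is both benzylic and α to the carbonyl, the non-polar medium and radical initiation disfavouring electrophilic attack on the dimethoxyarene.

Step 3
Reactants: 6 8,8-dibromo-2,5-dimethoxybicyclo[4.2.0]octa-1,3,5-trien-7-one
Product: 7 2,5-dimethoxybicyclo[4.2.0]octa-1,3,5-triene-7,8-dione (3,6-dimethoxybenzocyclobutenedione)
Conditions: CF3CO2Ag (2.2 equiv), MeCN/H2O, rt to 50 °C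
Reagents that add atoms: water (SMILES: O)
Why: silver-assisted solvolysis of the gem-dibromide (monovalent silver as halide acceptor) should give the gem-diol and hence the second carbonyl, the standard hydrolysis of an α,α-dihalo ketone to a 1,2-dione.

Step 4
Reactants: 8 acrolein
Product: 10 2-bromoprop-2-enal (2-bromoacrolein), via dibromopropanal 9 (not isolated)
Conditions: Br2 (1.0 equiv), CH2Cl2, −78 to 0 °C; then Et3N (1.05 equiv), 0 °C; used as a fresh solution
Reagents that add atoms: bromine (SMILES: BrBr)
Why: bromine addition to the enal followed by amine-mediated loss of HBr from the α-position (E1cB) is the standard bromination–dehydrobromination route to an α-bromo enal.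

Step 5
Reactants: 10 2-bromoprop-2-enal
Product: 12 (3S)-2-bromohexa-1,5-dien-3-ol, via borinate 11 (not isolated)
Conditions: (−)-Ipc2BOMe [from (+)-α-pinene], allylMgBr, Et2O, 0 °C to rt; then 10, −78 °C; then NaOH, H2O2, 0 °C to rt
Reagents that add atoms: allylmagnesium bromide (SMILES: C=CC[Mg]Br)
Why: Brown allylation through a chair Zimmerman–Traxler transition state, in which the isopinocampheyl groups derived from (+)-α-pinene direct the allyl group to the Si face of the aldehyde (the facial sense that gives (S)-1-phenylbut-3-en-1-ol from benzaldehyde), should set the (S) carbinol centre, and alkaline peroxide then cleaves borinate 11.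

Step 6
Reactants: 12 (3S)-2-bromohexa-1,5-dien-3-ol
Product: 13 tert-butyl{[(3S)-2-bromohexa-1,5-dien-3-yl]oxy}dimethylsilane
Conditions: TBSCl, imidazole, DMF, rt
Reagents that add atoms: tert-butyldimethylsilyl chloride (SMILES: CC(C)(C)[Si](C)(C)Cl)
Why: standard silylation of a secondary alcohol, which masks the hydroxyl for the organolithium step and the thermolysis without touching the stereocentre.

Step 7
Reactants: 13 tert-butyl{[(3S)-2-bromohexa-1,5-dien-3-yl]oxy}dimethylsilane
Product: 14 tert-butyl{[(3S)-2-bromo-6-methylhepta-1,5-dien-3-yl]oxy}dimethylsilane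
Conditions: 2-methyl-2-butene (large excess), (H2IMes)(PCy3)Cl2Ru=CHPh (second-generation Grubbs catalyst, 5 mol %), CH2Cl2, 40 °C
Reagents that add atoms: 2-methyl-2-butene (SMILES: CC=C(C)C)
Why: olefin cross-metathesis of the monosubstituted alkene with 2-methyl-2-butene should install the isopropylidene terminus, the hindered and electron-poor 2-bromoalkene being inert to the ruthenium carbene.

Step 8
Reactants: 14 tert-butyl{[(3S)-2-bromo-6-methylhepta-1,5-dien-3-yl]oxy}dimethylsilane; 7 2,5-dimethoxybicyclo[4.2.0]octa-1,3,5-triene-7,8-dione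
Product: 16 8-[(3S)-3-{[tert-butyl(dimethyl)silyl]oxy}-6-methylhepta-1,5-dien-2-yl]-8-hydroxy-2,5-dimethoxybicyclo[4.2.0]octa-1,3,5-trien-7-one (both C8 epimers), via vinyllithium 15 (not isolated)
Conditions: t-BuLi (2.05 equiv), Et2O, −78 °C; then cannulated into 7 (1.2 equiv), THF, −78 °C; aq. NH4Cl at −78 °C
Reagents that add atoms: none
Why: bromine–lithium exchange should give the 1-substituted vinyllithium, which adds once to one of the two equivalent strained carbonyl groups of 7 (1,2-addition of an organolithium to a benzocyclobutenedione), the new carbinol centre forming as an inconsequential epimer mixture because it is destroyed in step 9 while the (S) centre is untouched.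

Step 9
Reactants: 16 8-[(3S)-3-{[tert-butyl(dimethyl)silyl]oxy}-6-methylhepta-1,5-dien-2-yl]-8-hydroxy-2,5-dimethoxybicyclo[4.2.0]octa-1,3,5-trien-7-one
Product: 20 2-[(1S)-1-{[tert-butyl(dimethyl)silyl]oxy}-4-methylpent-3-en-1-yl]-5,8-dimethoxynaphthalene-1,4-diyl diacetate, via vinylketene 17 (not isolated), via dienone 18 (not isolated), via hydroquinone 19 (not isolated)
Conditions: degassed p-xylene (0.01 M), 138 °C, Ar; cooled, then Ac2O, pyridine, DMAP (cat.), rt
Reagents that add atoms: acetic anhydride (SMILES: CC(=O)OC(C)=O)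
Why: Heating should open the four-membered ring of 16 in a conrotatory 4π electrocyclic reaction, cyclobutenone strain release paying for the temporary loss of benzenoid aromaticity, and the hydroxyl on the breaking carbon turns outward (donor torquoselectivity) so that the alkenyl group of the o-quinoid vinylketene 17 lies next to the ketene. A thermally allowed disrotatory 6π electrocyclization of the ketene C=C, the exocyclic enol C=C and the C=CH2 group then joins the ketene carbon (later C4) to the terminal CH2 (later C3), which closes the new six-membered ring in a 6π-electrocyclic mode and restores the benzene ring in dienone 18; enolization gives hydroquinone 19, which is acetylated in the same flask before air can reach it. The closest known reaction type is the thermal ring expansion of 4-alkenyl-4-hydroxycyclobutenones and of alkenyl adducts of benzocyclobutenediones to hydroquinones (Moore rearrangement type). No stereocentre is formed, and the (S) centre lies outside the pericyclic array, bears no ionizable group under these neutral conditions and is kept from o-quinone methide chemistry by its silyl ether. The step needs torquoselectivity, regioselectivity and chemoselectivity: the hydroxyl donor secures inward rotation of the alkenyl group, the symmetry of the dione part and the CH2=C(R) pattern of the alkene put the chain on C2 and hydrogen on C3, and high dilution lets the intramolecular closure outrun ketene dimerization.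

Step 10
Reactants: 20 2-[(1S)-1-{[tert-butyl(dimethyl)silyl]oxy}-4-methylpent-3-en-1-yl]-5,8-dimethoxynaphthalene-1,4-diyl diacetate
Product: 21 2-[(1S)-1-{[tert-butyl(dimethyl)silyl]oxy}-4-methylpent-3-en-1-yl]-5,8-dioxo-5,8-dihydronaphthalene-1,4-diyl diacetate
Conditions: (NH4)2Ce(NO3)6 (3 equiv), MeCN/H2O, 0 °C
Reagents that add atoms: water (SMILES: O)
Why: oxidative demethylation of a 1,4-dimethoxyarene by tetravalent cerium should take only the dimethoxy ring to the quinone, because the oxygens of the side-chain ring are acetylated, so both methyl ethers leave oxidatively and regiospecifically while the trisubstituted alkene and the silyl ether tolerate the short exposure.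

Step 11
Reactants: 21 2-[(1S)-1-{[tert-butyl(dimethyl)silyl]oxy}-4-methylpent-3-en-1-yl]-5,8-dioxo-5,8-dihydronaphthalene-1,4-diyl diacetate
Product: 22 5,8-dihydroxy-2-[(1S)-1-hydroxy-4-methylpent-3-en-1-yl]naphthalene-1,4-dione (alkannin)
Conditions: Bu4NF·3H2O (5 equiv), THF, 0 °C to rt, Ar; then aq. NH4Cl
Reagents that add atoms: none
Why: fluoride should cleave the Si–O bond and, with the water of hydration, the two aryl acetates activated by the peri quinone carbonyls (acyl–oxygen cleavage), after which the naphthazarin equilibrates to the tautomer drawn and no bond to the stereocentre is broken.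

Step 12
Reactants: 22 alkannin; 23 tiglic acid [(2E)-2-methylbut-2-enoic acid]
Product: 24 (1S)-1-(5,8-dihydroxy-1,4-dioxo-1,4-dihydronaphthalen-2-yl)-4-methylpent-3-en-1-yl (2E)-2-methylbut-2-enoate (target)
Conditions: DCC (1.5 equiv), DMAP (0.2 equiv), CH2Cl2, 0 °C to rt
Reagents that add atoms: none
Why: Steglich esterification should acylate only the side-chain alcohol, because both phenolic hydroxyls are held in strong hydrogen bonds to the quinone carbonyls, and since the O–H and not the C–O bond reacts the (S) configuration is retained and the stable (E) geometry of the acid is kept.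

**Compound list**

1 | 2-bromo-1,4-dimethoxybenzene | COc1ccc(OC)c(Br)c1 | starting material
2 | 1,1-diethoxyethene | C=C(OCC)OCC | starting material
3 | 3,6-dimethoxybenzyne | COC1=CC=C(OC)C#C1 | intermediate
4 | 7,7-diethoxy-2,5-dimethoxybicyclo[4.2.0]octa-1,3,5-triene | CCOC1(OCC)Cc2c(OC)ccc(OC)c21 | intermediate
5 | 2,5-dimethoxybicyclo[4.2.0]octa-1,3,5-trien-7-one | COc1ccc(OC)c2c1CC2=O | intermediate
6 | 8,8-dibromo-2,5-dimethoxybicyclo[4.2.0]octa-1,3,5-trien-7-one | COc1ccc(OC)c2c1C(Br)(Br)C2=O | intermediate
7 | 2,5-dimethoxybicyclo[4.2.0]octa-1,3,5-triene-7,8-dione | COc1ccc(OC)c2c1C(=O)C2=O | intermediate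
8 | acrolein | C=CC=O | starting material
9 | 2,3-dibromopropanal (racemic) | O=CC(Br)CBr | intermediate
10 | 2-bromoprop-2-enal | C=C(Br)C=O | intermediate
11 | (3S)-2-bromohexa-1,5-dien-3-yl diisopinocampheylborinate | C=C(Br)[C@H](CC=C)OB([C@@H]1C[C@@H]2C[C@H]([C@H]1C)C2(C)C)[C@@H]1C[C@@H]2C[C@H]([C@H]1C)C2(C)C | intermediate
12 | (3S)-2-bromohexa-1,5-dien-3-ol | O[C@@H](CC=C)C(Br)=C | intermediate
13 | tert-butyl{[(3S)-2-bromohexa-1,5-dien-3-yl]oxy}dimethylsilane | CC(C)(C)[Si](C)(C)O[C@@H](CC=C)C(Br)=C | intermediate
14 | tert-butyl{[(3S)-2-bromo-6-methylhepta-1,5-dien-3-yl]oxy}dimethylsilane | CC(C)(C)[Si](C)(C)O[C@@H](CC=C(C)C)C(Br)=C | intermediate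
15 | [(3S)-3-{[tert-butyl(dimethyl)silyl]oxy}-6-methylhepta-1,5-dien-2-yl]lithium | CC(C)(C)[Si](C)(C)O[C@@H](CC=C(C)C)C([Li])=C | intermediate
16 | 8-[(3S)-3-{[tert-butyl(dimethyl)silyl]oxy}-6-methylhepta-1,5-dien-2-yl]-8-hydroxy-2,5-dimethoxybicyclo[4.2.0]octa-1,3,5-trien-7-one (both C8 epimers) | CC(C)(C)[Si](C)(C)O[C@@H](CC=C(C)C)C(=C)C1(O)C(=O)c2c(OC)ccc(OC)c21 | intermediate
17 | o-quinoid vinylketene: {(6Z)-6-[(3S)-3-{[tert-butyl(dimethyl)silyl]oxy}-1-hydroxy-6-methyl-2-methylidenehept-5-en-1-ylidene]-2,5-dimethoxycyclohexa-2,4-dien-1-ylidene}methanone | O=C=C1C(OC)=CC=C(OC)/C1=C(\O)C(=C)[C@@H](O[Si](C)(C)C(C)(C)C)CC=C(C)C | intermediate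
18 | 3-[(1S)-1-{[tert-butyl(dimethyl)silyl]oxy}-4-methylpent-3-en-1-yl]-4-hydroxy-5,8-dimethoxynaphthalen-1(2H)-one | O=C1CC([C@@H](O[Si](C)(C)C(C)(C)C)CC=C(C)C)=C(O)c2c(OC)ccc(OC)c12 | intermediate
19 | 2-[(1S)-1-{[tert-butyl(dimethyl)silyl]oxy}-4-methylpent-3-en-1-yl]-5,8-dimethoxynaphthalene-1,4-diol | Oc1cc([C@@H](O[Si](C)(C)C(C)(C)C)CC=C(C)C)c(O)c2c(OC)ccc(OC)c12 | intermediate
20 | 2-[(1S)-1-{[tert-butyl(dimethyl)silyl]oxy}-4-methylpent-3-en-1-yl]-5,8-dimethoxynaphthalene-1,4-diyl diacetate | CC(=O)Oc1cc([C@@H](O[Si](C)(C)C(C)(C)C)CC=C(C)C)c(OC(C)=O)c2c(OC)ccc(OC)c12 | intermediate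
21 | 2-[(1S)-1-{[tert-butyl(dimethyl)silyl]oxy}-4-methylpent-3-en-1-yl]-5,8-dioxo-5,8-dihydronaphthalene-1,4-diyl diacetate | CC(=O)Oc1cc([C@@H](O[Si](C)(C)C(C)(C)C)CC=C(C)C)c(OC(C)=O)c2C(=O)C=CC(=O)c12 | intermediate
22 | alkannin, 5,8-dihydroxy-2-[(1S)-1-hydroxy-4-methylpent-3-en-1-yl]naphthalene-1,4-dione | O[C@@H](CC=C(C)C)C1=CC(=O)c2c(O)ccc(O)c2C1=O | intermediate
23 | tiglic acid, (2E)-2-methylbut-2-enoic acid | C/C=C(\C)C(=O)O | starting material
24 | (1S)-1-(5,8-dihydroxy-1,4-dioxo-1,4-dihydronaphthalen-2-yl)-4-methylpent-3-en-1-yl (2E)-2-methylbut-2-enoate | C/C=C(\C)C(=O)O[C@@H](CC=C(C)C)C1=CC(=O)c2c(O)ccc(O)c2C1=O | target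

**Summary**

Total step count: 12. Longest linear sequence: 9 steps (steps 4 to 12).

Steps most likely to fail:

1. Step 9 (key step). The ring opening may need a temperature at which inward rotation of the alkenyl group is no longer exclusive or at which the ketene is lost to dimerization, and the hydroquinone may be oxidized before it is acetylated. The fallback builds the side-chain ring by a Dötz benzannulation instead; it sets out from 14 and 1 and comes back at 20. Dehydrobromination of 14 (LDA, THF, −78 °C) should give the terminal alkyne tert-butyl{[(3S)-6-methylhept-5-en-1-yn-3-yl]oxy}dimethylsilane F1. Bromine–lithium exchange on 1 (n-BuLi), addition to Cr(CO)6 and O-methylation with Me3OBF4 should give the zerovalent chromium carbene complex pentacarbonyl[(2,5-dimethoxyphenyl)(methoxy)methylidene]chromium F2. Heating F1 with F2 (THF, 50 °C) should give, after loss of the chromium carbonyl fragment, 2-[(1S)-1-{[tert-butyl(dimethyl)silyl]oxy}-4-methylpent-3-en-1-yl]-4,5,8-trimethoxynaphthalen-1-ol F3. Oxidative work-up with (NH4)2Ce(NO3)6 should convert this to 2-[(1S)-1-{[tert-butyl(dimethyl)silyl]oxy}-4-methylpent-3-en-1-yl]-5,8-dimethoxynaphthalene-1,4-dione F4, and reductive acetylation (Zn, Ac2O, pyridine) should then give 20.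

2. Step 8. The β-silyloxy vinyllithium may be lost by oxygen-to-carbon silyl migration or by β-elimination before it adds, and a second addition to the remaining carbonyl may compete. The fallback removes the silyl group from the organometallic altogether; it sets out from 12 (and uses 7) and comes back at 16. Cross-metathesis of 12 with 2-methyl-2-butene under the conditions of step 7 should give (3S)-2-bromo-6-methylhepta-1,5-dien-3-ol F5. Deprotonation with n-BuLi (1 equiv) and exchange with t-BuLi (2 equiv) in Et2O at −78 °C should give lithium (3S)-2-lithio-6-methylhepta-1,5-dien-3-olate F6, which cannot migrate a silyl group or expel a good leaving group. Its addition to 7 should give 8-hydroxy-8-[(3S)-3-hydroxy-6-methylhepta-1,5-dien-2-yl]-2,5-dimethoxybicyclo[4.2.0]octa-1,3,5-trien-7-one F7, and silylation of the secondary hydroxyl only (TBSCl, imidazole; the tertiary cyclobutenol is too hindered) should give 16.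

3. Step 11. Fluoride or hydroxide may add to the unsubstituted quinone double bond, or an acetyl group may migrate to the side-chain oxygen once the silyl group has gone, before the naphthazarin is released. The fallback reorders the endgame so that the silyl ether is removed before any quinone exists and the last step needs only a weak base; it sets out from 20 (and uses 23) and comes back at 24, bypassing 21 and 22. HF·pyridine (THF/pyridine, 0 °C) should cleave only the silyl ether of 20 to give 2-[(1S)-1-hydroxy-4-methylpent-3-en-1-yl]-5,8-dimethoxynaphthalene-1,4-diyl diacetate F8. Steglich esterification with 23 (DCC, DMAP) should give (1S)-1-(1,4-diacetoxy-5,8-dimethoxynaphthalen-2-yl)-4-methylpent-3-en-1-yl (2E)-2-methylbut-2-enoate F9. Oxidation with (NH4)2Ce(NO3)6 as in step 10 should give (1S)-1-(1,4-diacetoxy-5,8-dioxo-5,8-dihydronaphthalen-2-yl)-4-methylpent-3-en-1-yl (2E)-2-methylbut-2-enoate F10. Brief treatment with aq. NaHCO3 in MeOH at 0 °C should then cleave only the two peri-activated aryl acetates, leaving the hindered conjugated side-chain ester, and give 24.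

**Further compounds**

F1 | step 9 | tert-butyl{[(3S)-6-methylhept-5-en-1-yn-3-yl]oxy}dimethylsilane | C#C[C@@H](O[Si](C)(C)C(C)(C)C)CC=C(C)C
F2 | step 9 | pentacarbonyl[(2,5-dimethoxyphenyl)(methoxy)methylidene]chromium | COC(=[Cr])c1cc(OC)ccc1OC.[C-]#[O+].[C-]#[O+].[C-]#[O+].[C-]#[O+].[C-]#[O+]
F3 | step 9 | 2-[(1S)-1-{[tert-butyl(dimethyl)silyl]oxy}-4-methylpent-3-en-1-yl]-4,5,8-trimethoxynaphthalen-1-ol | COc1cc([C@@H](O[Si](C)(C)C(C)(C)C)CC=C(C)C)c(O)c2c(OC)ccc(OC)c12
F4 | step 9 | 2-[(1S)-1-{[tert-butyl(dimethyl)silyl]oxy}-4-methylpent-3-en-1-yl]-5,8-dimethoxynaphthalene-1,4-dione | CC(C)(C)[Si](C)(C)O[C@@H](CC=C(C)C)C1=CC(=O)c2c(OC)ccc(OC)c2C1=O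
F5 | step 8 | (3S)-2-bromo-6-methylhepta-1,5-dien-3-ol | O[C@@H](CC=C(C)C)C(Br)=C
F6 | step 8 | lithium (3S)-2-lithio-6-methylhepta-1,5-dien-3-olate | [Li]O[C@@H](CC=C(C)C)C([Li])=C
F7 | step 8 | 8-hydroxy-8-[(3S)-3-hydroxy-6-methylhepta-1,5-dien-2-yl]-2,5-dimethoxybicyclo[4.2.0]octa-1,3,5-trien-7-one | O[C@@H](CC=C(C)C)C(=C)C1(O)C(=O)c2c(OC)ccc(OC)c21
F8 | step 11 | 2-[(1S)-1-hydroxy-4-methylpent-3-en-1-yl]-5,8-dimethoxynaphthalene-1,4-diyl diacetate | CC(=O)Oc1cc([C@@H](O)CC=C(C)C)c(OC(C)=O)c2c(OC)ccc(OC)c12
F9 | step 11 | (1S)-1-(1,4-diacetoxy-5,8-dimethoxynaphthalen-2-yl)-4-methylpent-3-en-1-yl (2E)-2-methylbut-2-enoate | C/C=C(\C)C(=O)O[C@@H](CC=C(C)C)c1cc(OC(C)=O)c2c(OC)ccc(OC)c2c1OC(C)=O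
F10 | step 11 | (1S)-1-(1,4-diacetoxy-5,8-dioxo-5,8-dihydronaphthalen-2-yl)-4-methylpent-3-en-1-yl (2E)-2-methylbut-2-enoate | C/C=C(\C)C(=O)O[C@@H](CC=C(C)C)c1cc(OC(C)=O)c2C(=O)C=CC(=O)c2c1OC(C)=O
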